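**Retrosynthetic overview**
- The usual plan (auxiliary-controlled enolate alkylation plus Wittig/HWE olefination) is set aside. The skeleton is cut at the sp3–sp2 bond between C5 and C6 into an alpha-allyl acid (fragment A) and a stereodefined 2-iodoallyl alcohol (fragment B), joined by a protecting-group-free B-alkyl Suzuki coupling; O-acetylation comes last.
- Fragment A: the only stereocentre (C2) is set directly on the free acid by an enantioselective boron-enolate Ireland–Claisen rearrangement of an achiral allyl ester made from diallyl malonate and homoprenyl bromide.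
- Fragment B: a one-pot 1,3-dilithiopropyne linchpin (3-furylmethyl bromide, then methyl chloroformate) gives an ynoate; syn-hydrostannation/iodination and reduction fix the alkene geometry before the coupling.
- No ring is formed: the furan ring is bought in and carried through.

Assumption: 3-(bromomethyl)furan, propyne and 5-bromo-2-methylpent-2-ene are bought, the (R,R)-bromoborane of step 3 is made beforehand as a reagent from (R,R)-1,2-diphenylethane-1,2-diamine, and its sense of induction is taken from the chair model given in step 3 (the (S,S)-antipode is used in the same way should the first assay show the opposite enantiomer).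

**Route**

Step 1
Reactants: 1 diallyl malonate; 2 5-bromo-2-methylpent-2-ene
Product: 4 diallyl 2-(4-methylpent-3-en-1-yl)malonate, via sodium diallyl malonate enolate 3 (not isolated)
Conditions: NaH, THF/DMF, 0 °C; then 2, NaI (cat.), 60 °C (1 in 1.5-fold excess)
Reagents that add atoms: none
Why: Malonic ester alkylation (SN2) of the soft sodium enolate by a primary bromide, with excess malonate suppressing dialkylation.

Step 2
Reactants: 4 diallyl 2-(4-methylpent-3-en-1-yl)malonate
Product: 5 allyl 6-methylhept-5-enoate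
Conditions: LiCl, H2O, DMSO, 150 °C
Reagents that add atoms: none
Why: Krapcho dealkoxycarbonylation removes one allyl ester group and leaves the mono-allyl ester and the trisubstituted alkene untouched.

Step 3
Reactants: 5 allyl 6-methylhept-5-enoate
Product: 8 (2S)-6-methyl-2-(prop-2-en-1-yl)hept-5-enoic acid, via E(O) boron ketene acetal 6 (not isolated), via boron carboxylate 7 (not isolated)
Conditions: (4R,5R)-2-bromo-1,3-bis{[3,5-bis(trifluoromethyl)phenyl]sulfonyl}-4,5-diphenyl-1,3,2-diazaborolidine (1.2 equiv), Et3N, toluene/hexane, −78 °C; then −20 °C, several days; aqueous work-up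
Reagents that add atoms: none
Why: Enantioselective boron-enolate Ireland–Claisen rearrangement (Corey-type chiral diazaborolidine), in which the C2-symmetric controller forms the E(O) boron ketene acetal and its chair [3,3] shift delivers the allyl terminus to the Re face of C2, setting the S centre and releasing the free acid on work-up.

Step 4
Reactants: 9 propyne; 10 3-(bromomethyl)furan
Product: 13 methyl 5-(furan-3-yl)pent-2-ynoate, via 1,3-dilithiopropyne 11 (not isolated), via lithium 4-(furan-3-yl)but-1-yn-1-ide 12 (not isolated)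
Conditions: n-BuLi (2.1 equiv), TMEDA, Et2O/hexane, 0 °C to rt; 10, −78 to 0 °C; ClCO2Me, −78 °C
Reagents that add atoms: methyl chloroformate, COC(=O)Cl
Why: Dianion linchpin alkylation (Hooz-type), in which the sp3 carbanion of 1,3-dilithiopropyne displaces the reactive furylmethyl bromide by SN2 and the surviving acetylide is then acylated by the chloroformate.

Step 5
Reactants: 13 methyl 5-(furan-3-yl)pent-2-ynoate
Product: 15 methyl (2E)-5-(furan-3-yl)-2-iodopent-2-enoate, via alpha-stannyl enoate 14 (not isolated)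
Conditions: Bu3SnH, Pd(PPh3)4 (2 mol%), THF, 0 °C to rt; then I2, 0 °C, dark; aq. KF/Na2S2O3
Reagents that add atoms: iodine, II
Why: Palladium-catalysed syn-hydrostannation of a 2-ynoate places tin on the alpha carbon and hydrogen on the beta carbon on the same face, and iododestannylation goes with retention, so the ester carbon and the furylethyl chain end up cis.

Step 6
Reactants: 15 methyl (2E)-5-(furan-3-yl)-2-iodopent-2-enoate
Product: 16 (2E)-5-(furan-3-yl)-2-iodopent-2-en-1-ol
Conditions: i-Bu2AlH (2.3 equiv), CH2Cl2, −78 °C; aq. KNaC4H4O6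
Reagents that add atoms: none
Why: 1,2-Reduction of the enoate by i-Bu2AlH at low temperature gives the allylic alcohol without touching the vinyl iodide or the alkene geometry.

Step 7
Reactants: 8 (2S)-6-methyl-2-(prop-2-en-1-yl)hept-5-enoic acid; 16 (2E)-5-(furan-3-yl)-2-iodopent-2-en-1-ol
Product: 18 (2R,6Z)-9-(furan-3-yl)-6-(hydroxymethyl)-2-(4-methylpent-3-en-1-yl)non-6-enoic acid, via B-alkyl-9-BBN acyloxyborane 17 (not isolated)
Conditions: 9-BBN (2.3 equiv), THF, 0 °C to rt; then 16, Pd(dppf)Cl2 (5 mol%), AsPh3, Cs2CO3, DMF/H2O, rt; work-up at pH 4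
Reagents that add atoms: none
Why: B-alkyl Suzuki–Miyaura coupling, in which 9-BBN hydroborates only the terminal alkene (the acid O–H takes one equivalent as an acyloxyborane that the aqueous base hydrolyses) and oxidative addition, transmetalation and reductive elimination at the vinyl iodide go with retention, giving the Z trisubstituted alkene while C2 is untouched (its descriptor changes from S to R only by CIP priority).

Step 8
Reactants: 18 (2R,6Z)-9-(furan-3-yl)-6-(hydroxymethyl)-2-(4-methylpent-3-en-1-yl)non-6-enoic acid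
Product: 20 (2R,6Z)-6-[(acetyloxy)methyl]-9-(furan-3-yl)-2-(4-methylpent-3-en-1-yl)non-6-enoic acid, via mixed acetic anhydride 19 (not isolated)
Conditions: Ac2O (3 equiv), pyridine, DMAP (cat.), CH2Cl2, 0 °C to rt; then H2O/THF, NaHCO3, rt; work-up at pH 4
Reagents that add atoms: acetic anhydride, CC(=O)OC(C)=O
Why: DMAP-catalysed O-acetylation (nucleophilic acyl substitution) of the primary allylic alcohol, after which the mixed anhydride formed at the acid is cleaved by mild aqueous hydrolysis that leaves the acetate ester intact.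

**Compound list**
1 | diallyl malonate (diprop-2-en-1-yl propanedioate) | C=CCOC(=O)CC(=O)OCC=C | starting material
2 | 5-bromo-2-methylpent-2-ene | CC(C)=CCCBr | starting material
3 | sodium enolate of diallyl malonate | C=CCOC(=O)[CH-]C(=O)OCC=C.[Na+] | intermediate
4 | diallyl 2-(4-methylpent-3-en-1-yl)malonate | CC(C)=CCCC(C(=O)OCC=C)C(=O)OCC=C | intermediate
5 | allyl 6-methylhept-5-enoate | CC(C)=CCCCC(=O)OCC=C | intermediate
6 | E(O) boron ketene acetal of 5 (O-allyl, O-[(4R,5R)-diazaborolidin-2-yl]; alkyl chain trans to the O–B oxygen) | C=CCO/C(OB1N(S(=O)(=O)c2cc(cc(c2)C(F)(F)F)C(F)(F)F)[C@H](c2ccccc2)[C@@H](c2ccccc2)N1S(=O)(=O)c1cc(cc(c1)C(F)(F)F)C(F)(F)F)=C\CCC=C(C)C | intermediate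
7 | boron carboxylate: (4R,5R)-diazaborolidin-2-yl (2S)-6-methyl-2-(prop-2-en-1-yl)hept-5-enoate | C=CC[C@H](CCC=C(C)C)C(=O)OB1N(S(=O)(=O)c2cc(cc(c2)C(F)(F)F)C(F)(F)F)[C@H](c2ccccc2)[C@@H](c2ccccc2)N1S(=O)(=O)c1cc(cc(c1)C(F)(F)F)C(F)(F)F | intermediate
8 | (2S)-6-methyl-2-(prop-2-en-1-yl)hept-5-enoic acid | C=CC[C@H](CCC=C(C)C)C(=O)O | intermediate
9 | propyne | CC#C | starting material
10 | 3-(bromomethyl)furan | BrCc1ccoc1 | starting material
11 | 1,3-dilithiopropyne | [Li]CC#C[Li] | intermediate
12 | lithium 4-(furan-3-yl)but-1-yn-1-ide | [Li]C#CCCc1ccoc1 | intermediate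
13 | methyl 5-(furan-3-yl)pent-2-ynoate | COC(=O)C#CCCc1ccoc1 | intermediate
14 | methyl (2E)-5-(furan-3-yl)-2-(tributylstannyl)pent-2-enoate | COC(=O)/C(=C\CCc1ccoc1)[Sn](CCCC)(CCCC)CCCC | intermediate
15 | methyl (2E)-5-(furan-3-yl)-2-iodopent-2-enoate | COC(=O)/C(I)=C\CCc1ccoc1 | intermediate
16 | (2E)-5-(furan-3-yl)-2-iodopent-2-en-1-ol | OC/C(I)=C\CCc1ccoc1 | intermediate
17 | B-alkyl-9-BBN acyloxyborane of 8 (9-BBN on the chain terminus and on the carboxylate oxygen) | B1(C2CCCC1CCC2)CCC[C@H](CCC=C(C)C)C(=O)OB1C2CCCC1CCC2 | intermediate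
18 | (2R,6Z)-9-(furan-3-yl)-6-(hydroxymethyl)-2-(4-methylpent-3-en-1-yl)non-6-enoic acid | OC/C(=C\CCc1ccoc1)CCC[C@H](CCC=C(C)C)C(=O)O | intermediate
19 | mixed acetic anhydride of 20 | CC(=O)OC/C(=C\CCc1ccoc1)CCC[C@H](CCC=C(C)C)C(=O)OC(C)=O | intermediate
20 | (2R,6Z)-6-[(acetyloxy)methyl]-9-(furan-3-yl)-2-(4-methylpent-3-en-1-yl)non-6-enoic acid | CC(=O)OC/C(=C\CCc1ccoc1)CCC[C@H](CCC=C(C)C)C(=O)O | target

**Step count and risks**
Total step count: 8. Longest linear sequence: 5 steps (steps 1, 2, 3, 7, 8 or steps 4, 5, 6, 7, 8).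

Most likely to fail, in this order:

Step 3. The boron Ireland–Claisen is known mainly for allyl esters that carry a substituent on the allyl terminus; here the only new stereocentre is C2, so the enantiomeric excess, the rate and the absolute sense all need to be confirmed on a small run. The fallback gives up the rearrangement for an auxiliary-controlled alkylation; it sets out from 5 and comes back at 8. Saponification of 5 (LiOH, THF/H2O) gives 6-methylhept-5-enoic acid F1. Pivaloyl chloride/Et3N turns it into 6-methylhept-5-enoic pivalic anhydride F2, which acylates lithiated (4R)-4-benzyl-1,3-oxazolidin-2-one to give (4R)-4-benzyl-3-(6-methylhept-5-enoyl)-1,3-oxazolidin-2-one F3. NaN(SiMe3)2 in THF at −78 °C gives the sodium Z(O)-enolate of the imide F4, which allyl iodide alkylates on the face away from the benzyl group to give (4R)-4-benzyl-3-[(2S)-6-methyl-2-(prop-2-en-1-yl)hept-5-enoyl]-1,3-oxazolidin-2-one F5. LiOH/H2O2 at 0 °C then releases 8.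

Step 7. Hydroboration and coupling are run on the unprotected acid; the acyloxyborane may be reduced slowly by excess 9-BBN or may slow transmetalation. The fallback changes to a masked-acid union; it sets out from 8 (with 16) and comes back at 18. MeI/K2CO3 in DMF gives methyl (2S)-6-methyl-2-(prop-2-en-1-yl)hept-5-enoate F6. One equivalent of 9-BBN gives the B-alkyl-9-BBN of the ester F7, which is coupled to 16 under the same Pd(dppf)Cl2/Cs2CO3 conditions to give methyl (2R,6Z)-9-(furan-3-yl)-6-(hydroxymethyl)-2-(4-methylpent-3-en-1-yl)non-6-enoate F8. LiOH in THF/H2O then gives 18.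

Step 4. The dianion must be formed cleanly, and the bromide can be attacked twice or the furan metalated. The fallback replaces the one-pot dianion by a stepwise silyl-propargyl route; it sets out from 10 and comes back at 13. 1-(Trimethylsilyl)propyne with n-BuLi/TMEDA gives 3-lithio-1-(trimethylsilyl)propyne F9, which is alkylated by 10 to give 3-[4-(trimethylsilyl)but-3-yn-1-yl]furan F10. K2CO3/MeOH removes the silyl group to give 3-(but-3-yn-1-yl)furan F11. n-BuLi at −78 °C gives the acetylide 12, and ClCO2Me then gives 13.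

**Further compounds**
F1 | step 3 | 6-methylhept-5-enoic acid | CC(C)=CCCCC(=O)O
F2 | step 3 | 6-methylhept-5-enoic pivalic anhydride | CC(C)=CCCCC(=O)OC(=O)C(C)(C)C
F3 | step 3 | (4R)-4-benzyl-3-(6-methylhept-5-enoyl)-1,3-oxazolidin-2-one | CC(C)=CCCCC(=O)N1[C@H](Cc2ccccc2)COC1=O
F4 | step 3 | sodium Z(O)-enolate of F3 | CC(C)=CCC/C=C(\[O-])N1[C@H](Cc2ccccc2)COC1=O.[Na+]
F5 | step 3 | (4R)-4-benzyl-3-[(2S)-6-methyl-2-(prop-2-en-1-yl)hept-5-enoyl]-1,3-oxazolidin-2-one | C=CC[C@H](CCC=C(C)C)C(=O)N1[C@H](Cc2ccccc2)COC1=O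
F6 | step 7 | methyl (2S)-6-methyl-2-(prop-2-en-1-yl)hept-5-enoate | C=CC[C@H](CCC=C(C)C)C(=O)OC
F7 | step 7 | B-alkyl-9-BBN of F6 | B1(C2CCCC1CCC2)CCC[C@H](CCC=C(C)C)C(=O)OC
F8 | step 7 | methyl (2R,6Z)-9-(furan-3-yl)-6-(hydroxymethyl)-2-(4-methylpent-3-en-1-yl)non-6-enoate | OC/C(=C\CCc1ccoc1)CCC[C@H](CCC=C(C)C)C(=O)OC
F9 | step 4 | 3-lithio-1-(trimethylsilyl)propyne | [Li]CC#C[Si](C)(C)C
F10 | step 4 | 3-[4-(trimethylsilyl)but-3-yn-1-yl]furan | C[Si](C)(C)C#CCCc1ccoc1
F11 | step 4 | 3-(but-3-yn-1-yl)furan | C#CCCc1ccoc1
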